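**Retrosynthetic overview**

1. The C3–O ester bond is made last: a MOM-protected (2R,3R)-flavan-3-ol is esterified with 4-O-acetylferulic acid (Steglich), and one acid step then removes four MOM groups and the acetate.
2. Ring C is opened at two bonds to ring A at once, O1–C8a and C4–C4a: 3,5-bis(methoxymethoxy)benzyne plus the sodium alkoxide of an acyclic (1R,2S)-1-aryl-2-benzyloxy-3-bromopropan-1-ol.
3. Enabling feature: in ring A, C8a (carrying O1) and C4a (carrying the C4 methylene) are neighbouring carbons and the C5 oxygen is ortho to C4a; in the aryne C4a≡C8a this alkoxy group sends the alkoxide to C8a and leaves the carbanion on C4a, which alkylates C4.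
4. The acyclic partner comes from an Evans syn-glycolate aldol of the ring B aldehyde (sets C2 and C3), LiBH4 reduction (the imide carbonyl becomes C4) and Appel bromination.
5. Ring order: rings A and B are bought as arenes (phloroglucinol, methyl 4-O-methylgallate); ring C is the only ring made, in the key step.

Key step: step 11

Assumption: the target is read as (2R,3R), the 2,3-cis (epi) series; the 4-O-methylgallate ester, the oxazolidinone, the acid chloride and the acetylated ferulic acid used below are taken as catalogue compounds.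

**Route**

Step 1
Reactants: 1 phloroglucinol
Product: 2 3,5-bis(methoxymethoxy)phenol
Conditions: MOMCl (2.0 equiv), i-Pr2NEt, DMF, 0 °C → rt; chromatography
Reagents that add atoms: chloromethyl methyl ether (MOMCl), COCCl
Why: Williamson-type O-alkylation (MOM acetal formation) of the threefold-symmetric triphenol with two equivalents of MOMCl should give the bis-ether as a single constitutional isomer, to be separated by chromatography from the mono- and tris-ethers that a statistical alkylation also forms.

Step 2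
Reactants: 2 3,5-bis(methoxymethoxy)phenol
Product: 3 2-bromo-3,5-bis(methoxymethoxy)phenol
Conditions: NBS (1.0 equiv), CH2Cl2, −78 → −40 °C
Reagents that add atoms: N-bromosuccinimide, O=C1CCC(=O)N1Br
Why: Electrophilic aromatic bromination of the free phenol should occur ortho to the hydroxyl, because the two equivalent positions between OH and OMOM are less hindered than the position between the two OMOM groups, and any 4-bromo isomer is removed by chromatography.

Step 3
Reactants: 3 2-bromo-3,5-bis(methoxymethoxy)phenol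
Product: 6 3,5-bis(methoxymethoxy)-2-(trimethylsilyl)phenyl trifluoromethanesulfonate, via aryl silyl ether 4 (not isolated), via lithium phenoxide 5 (not isolated)
Conditions: HMDS, THF, 70 °C, then evaporate; n-BuLi, THF, −78 °C; Tf2O, −78 °C
Reagents that add atoms: hexamethyldisilazane, C[Si](C)(C)N[Si](C)(C)C; trifluoromethanesulfonic anhydride, O=S(=O)(OS(=O)(=O)C(F)(F)F)C(F)(F)F
Why: This is the standard preparation of an o-silylaryl triflate aryne precursor by O-silylation, bromine–lithium exchange, retro-Brook 1,3-silyl shift from O to C and O-triflation of the phenoxide, with the exchange at −78 °C outrunning MOM-directed ortho-lithiation.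

Step 4
Reactants: 7 methyl 3,5-dihydroxy-4-methoxybenzoate
Product: 8 methyl 4-methoxy-3,5-bis(methoxymethoxy)benzoate
Conditions: MOMCl (2.5 equiv), i-Pr2NEt, CH2Cl2, 0 °C → rt
Reagents that add atoms: chloromethyl methyl ether (MOMCl), COCCl
Why: MOM protection (O-alkylation) of both phenols under amine base should be clean, since the methyl ester and the methyl ether are inert.

Step 5
Reactants: 8 methyl 4-methoxy-3,5-bis(methoxymethoxy)benzoate
Product: 9 [4-methoxy-3,5-bis(methoxymethoxy)phenyl]methanol
Conditions: LiAlH4, THF, 0 °C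
Reagents that add atoms: none
Why: Hydride reduction of the aryl ester to the benzylic alcohol leaves MOM acetals and aryl ethers untouched.

Step 6
Reactants: 9 [4-methoxy-3,5-bis(methoxymethoxy)phenyl]methanol
Product: 10 4-methoxy-3,5-bis(methoxymethoxy)benzaldehyde
Conditions: activated MnO2, CH2Cl2, rt
Reagents that add atoms: none
Why: Heterogeneous MnO2 oxidation is selective for benzylic alcohols and stops at the aldehyde.

Step 7
Reactants: 11 (S)-4-benzyl-1,3-oxazolidin-2-one, 12 2-(benzyloxy)acetyl chloride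
Product: 13 (S)-4-benzyl-3-[2-(benzyloxy)acetyl]-1,3-oxazolidin-2-one
Conditions: Et3N, DMAP (cat.), CH2Cl2, 0 °C → rt
Reagents that add atoms: none
Why: N-acylation of the oxazolidinone by the acid chloride under DMAP acyl-transfer catalysis does not touch the auxiliary stereocentre.

Step 8
Reactants: 13 (S)-4-benzyl-3-[2-(benzyloxy)acetyl]-1,3-oxazolidin-2-one, 10 4-methoxy-3,5-bis(methoxymethoxy)benzaldehyde
Product: 15 (4S)-4-benzyl-3-[(2S,3R)-2-(benzyloxy)-3-hydroxy-3-[4-methoxy-3,5-bis(methoxymethoxy)phenyl]propanoyl]-1,3-oxazolidin-2-one, via boron enolate 14 (not isolated)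
Conditions: Bu2BOTf, Et3N, CH2Cl2, −78 → 0 °C; then 10, −78 → 0 °C; H2O2, MeOH, pH 7 buffer, 0 °C
Reagents that add atoms: none
Why: In this Evans syn-aldol reaction the (Z)-boron enolate 14 should react through a closed Zimmerman–Traxler transition state in which the benzyl group of the (S)-auxiliary blocks one enolate face, so that the (2S,3R) syn adduct is expected and both future stereocentres are fixed (C3 from the α-carbon, C2 from the carbinol carbon).

Step 9
Reactants: 15 (4S)-4-benzyl-3-[(2S,3R)-2-(benzyloxy)-3-hydroxy-3-[4-methoxy-3,5-bis(methoxymethoxy)phenyl]propanoyl]-1,3-oxazolidin-2-one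
Product: 16 (1R,2R)-2-(benzyloxy)-1-[4-methoxy-3,5-bis(methoxymethoxy)phenyl]propane-1,3-diol
Conditions: LiBH4, MeOH (1 equiv), THF, 0 °C
Reagents that add atoms: none
Why: Reductive cleavage of the imide with LiBH4 turns the acyl carbon into the primary alcohol (future C4) and releases the auxiliary without any bond change at the two stereocentres (the descriptor at the benzyloxy carbon changes only through priority).

Step 10
Reactants: 16 (1R,2R)-2-(benzyloxy)-1-[4-methoxy-3,5-bis(methoxymethoxy)phenyl]propane-1,3-diol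
Product: 17 (1R,2S)-2-(benzyloxy)-3-bromo-1-[4-methoxy-3,5-bis(methoxymethoxy)phenyl]propan-1-ol
Conditions: CBr4 (1.1 equiv), PPh3 (1.15 equiv), CH2Cl2, 0 °C
Reagents that add atoms: tetrabromomethane, BrC(Br)(Br)Br
Why: In this Appel reaction the oxyphosphonium salt should form faster at the unhindered primary hydroxyl than at the secondary benzylic one and is displaced by bromide in an SN2 step at a carbon that is not stereogenic.

Step 11
Reactants: 17 (1R,2S)-2-(benzyloxy)-3-bromo-1-[4-methoxy-3,5-bis(methoxymethoxy)phenyl]propan-1-ol, 6 3,5-bis(methoxymethoxy)-2-(trimethylsilyl)phenyl trifluoromethanesulfonate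
Product: 21 (2R,3R)-3-(benzyloxy)-2-[4-methoxy-3,5-bis(methoxymethoxy)phenyl]-5,7-bis(methoxymethoxy)chromane, via sodium alkoxide 18 (not isolated), via aryne 19 (not isolated), via aryl anion 20 (not isolated)
Conditions: NaH (1.1 equiv), THF, 0 °C; then 6 (1.5 equiv), CsF, 18-crown-6, THF, 0 °C → rt
Reagents that add atoms: none
Why: Proposed new method: sodium alkoxide 18 should add to aryne 19, released from 6 by fluoride, and the aryl anion 20 so formed should displace the primary bromide in the same flask, making O1–C8a and C4–C4a in one operation; the closest known reaction types are the aryne annulations in which an O- or N-nucleophile adds to the aryne and the aryl anion then cyclises onto a tethered ester or Michael acceptor (salicylate-to-xanthone annulation), and the Parham cyclialkylation of an ortho-metalated aryl ether onto a primary halide. Ring C closes in the 6-exo-tet mode, the C–Br bond lying outside the forming six-membered ring. No new stereocentre is created: C2 and C3 come from the aldol and no bond to either carbon is made or broken, so the syn (1R,2S) precursor maps onto the cis (2R,3R) chromane. The step needs regioselective addition to the unsymmetrical aryne, and the methoxymethoxy group next to the triple bond secures it: its inductive pull and the resulting aryne distortion direct the oxygen nucleophile to the distal carbon (future C8a, meta to that group) and place the carbanion on the proximal carbon (future C4a, ortho to it, where the MOM oxygen can also hold the cation). The step also needs C-alkylation to outrun O-alkylation and proton transfer: the benzyl ether on C3 rules out epoxide formation and Payne-type shifts, 4-exo-tet oxetane closure of the hindered secondary alkoxide should be slow at 0 °C, and NaH in an aprotic medium leaves no acid stronger than THF for the aryl anion.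

Step 12
Reactants: 21 (2R,3R)-3-(benzyloxy)-2-[4-methoxy-3,5-bis(methoxymethoxy)phenyl]-5,7-bis(methoxymethoxy)chromane
Product: 22 (2R,3R)-2-[4-methoxy-3,5-bis(methoxymethoxy)phenyl]-5,7-bis(methoxymethoxy)chroman-3-ol
Conditions: H2 (1 atm), Pd(OH)2/C, EtOAc/EtOH, rt
Reagents that add atoms: none
Why: Catalytic hydrogenolysis should cleave the alkyl benzyl ether while MOM acetals are stable and the ring C2–O1 bond, though benzylic, is known to survive hydrogenolytic debenzylation in flavan-3-ol chemistry.

Step 13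
Reactants: 22 (2R,3R)-2-[4-methoxy-3,5-bis(methoxymethoxy)phenyl]-5,7-bis(methoxymethoxy)chroman-3-ol, 23 (E)-3-(4-acetoxy-3-methoxyphenyl)prop-2-enoic acid
Product: 24 (2R,3R)-2-[4-methoxy-3,5-bis(methoxymethoxy)phenyl]-5,7-bis(methoxymethoxy)chroman-3-yl (E)-3-(4-acetoxy-3-methoxyphenyl)prop-2-enoate
Conditions: DCC, DMAP (cat.), CH2Cl2, 0 °C → rt
Reagents that add atoms: none
Why: Steglich esterification (carbodiimide activation with DMAP acyl transfer) should acylate the hindered axial 3-OH with retention, and the E-alkene and aryl acetate of 23 are not affected.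

Step 14
Reactants: 24 (2R,3R)-2-[4-methoxy-3,5-bis(methoxymethoxy)phenyl]-5,7-bis(methoxymethoxy)chroman-3-yl (E)-3-(4-acetoxy-3-methoxyphenyl)prop-2-enoate
Product: 25 4'-O-methylepigallocatechin-3-O-ferulate
Conditions: HCl (1.25 M in MeOH), THF, 0 °C → rt, argon
Reagents that add atoms: none
Why: Acid-catalysed transacetalisation to methanol should remove the four MOM groups and acid methanolysis of the unhindered aryl acetate should be faster than that of the hindered, conjugated secondary ferulate (as in acidic global deprotection of acylated caffeoyl esters), while the non-enolisable stereocentres C2 and C3 are not at risk in dilute acid at room temperature.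

**Compound list**

1 | phloroglucinol (benzene-1,3,5-triol) | Oc1cc(O)cc(O)c1 | starting material
2 | 3,5-bis(methoxymethoxy)phenol | COCOc1cc(O)cc(OCOC)c1 | intermediate
3 | 2-bromo-3,5-bis(methoxymethoxy)phenol | COCOc1cc(O)c(Br)c(OCOC)c1 | intermediate
4 | [2-bromo-3,5-bis(methoxymethoxy)phenoxy]trimethylsilane | COCOc1cc(O[Si](C)(C)C)c(Br)c(OCOC)c1 | intermediate
5 | lithium 3,5-bis(methoxymethoxy)-2-(trimethylsilyl)phenoxide | COCOc1cc([O-])c([Si](C)(C)C)c(OCOC)c1.[Li+] | intermediate
6 | 3,5-bis(methoxymethoxy)-2-(trimethylsilyl)phenyl trifluoromethanesulfonate | COCOc1cc(OS(=O)(=O)C(F)(F)F)c([Si](C)(C)C)c(OCOC)c1 | intermediate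
7 | methyl 3,5-dihydroxy-4-methoxybenzoate | COC(=O)c1cc(O)c(OC)c(O)c1 | starting material
8 | methyl 4-methoxy-3,5-bis(methoxymethoxy)benzoate | COC(=O)c1cc(OCOC)c(OC)c(OCOC)c1 | intermediate
9 | [4-methoxy-3,5-bis(methoxymethoxy)phenyl]methanol | OCc1cc(OCOC)c(OC)c(OCOC)c1 | intermediate
10 | 4-methoxy-3,5-bis(methoxymethoxy)benzaldehyde | O=Cc1cc(OCOC)c(OC)c(OCOC)c1 | intermediate
11 | (S)-4-benzyl-1,3-oxazolidin-2-one | O=C1N[C@@H](Cc2ccccc2)CO1 | starting material
12 | 2-(benzyloxy)acetyl chloride | O=C(Cl)COCc1ccccc1 | starting material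
13 | (S)-4-benzyl-3-[2-(benzyloxy)acetyl]-1,3-oxazolidin-2-one | O=C(COCc1ccccc1)N1[C@@H](Cc2ccccc2)COC1=O | intermediate
14 | dibutylboron (Z)-enolate of 13 | CCCCB(CCCC)O/C(=C\OCc1ccccc1)N1[C@@H](Cc2ccccc2)COC1=O | intermediate
15 | (4S)-4-benzyl-3-[(2S,3R)-2-(benzyloxy)-3-hydroxy-3-[4-methoxy-3,5-bis(methoxymethoxy)phenyl]propanoyl]-1,3-oxazolidin-2-one | O[C@@H]([C@H](OCc1ccccc1)C(=O)N1[C@@H](Cc2ccccc2)COC1=O)c1cc(OCOC)c(OC)c(OCOC)c1 | intermediate
16 | (1R,2R)-2-(benzyloxy)-1-[4-methoxy-3,5-bis(methoxymethoxy)phenyl]propane-1,3-diol | O[C@@H]([C@H](OCc1ccccc1)CO)c1cc(OCOC)c(OC)c(OCOC)c1 | intermediate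
17 | (1R,2S)-2-(benzyloxy)-3-bromo-1-[4-methoxy-3,5-bis(methoxymethoxy)phenyl]propan-1-ol | O[C@@H]([C@H](OCc1ccccc1)CBr)c1cc(OCOC)c(OC)c(OCOC)c1 | intermediate
18 | sodium (1R,2S)-2-(benzyloxy)-3-bromo-1-[4-methoxy-3,5-bis(methoxymethoxy)phenyl]propan-1-olate | [Na+].[O-][C@@H]([C@H](OCc1ccccc1)CBr)c1cc(OCOC)c(OC)c(OCOC)c1 | intermediate
19 | 3,5-bis(methoxymethoxy)benzyne (1,2-didehydro-3,5-bis(methoxymethoxy)benzene) | COCOC1=CC(OCOC)=CC#C1 | intermediate
20 | sodium 2-{[(1R,2S)-2-(benzyloxy)-3-bromo-1-[4-methoxy-3,5-bis(methoxymethoxy)phenyl]propyl]oxy}-4,6-bis(methoxymethoxy)benzen-1-ide | COCOc1cc(OCOC)[c-]c(O[C@@H]([C@H](OCc2ccccc2)CBr)c2cc(OCOC)c(OC)c(OCOC)c2)c1.[Na+] | intermediate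
21 | (2R,3R)-3-(benzyloxy)-2-[4-methoxy-3,5-bis(methoxymethoxy)phenyl]-5,7-bis(methoxymethoxy)chromane | C(O[C@@H]1Cc2c(OCOC)cc(OCOC)cc2O[C@@H]1c1cc(OCOC)c(OC)c(OCOC)c1)c1ccccc1 | intermediate
22 | (2R,3R)-2-[4-methoxy-3,5-bis(methoxymethoxy)phenyl]-5,7-bis(methoxymethoxy)chroman-3-ol | O[C@@H]1Cc2c(OCOC)cc(OCOC)cc2O[C@@H]1c1cc(OCOC)c(OC)c(OCOC)c1 | intermediate
23 | (E)-3-(4-acetoxy-3-methoxyphenyl)prop-2-enoic acid (4-O-acetylferulic acid) | COc1cc(/C=C/C(=O)O)ccc1OC(C)=O | starting material
24 | (2R,3R)-2-[4-methoxy-3,5-bis(methoxymethoxy)phenyl]-5,7-bis(methoxymethoxy)chroman-3-yl (E)-3-(4-acetoxy-3-methoxyphenyl)prop-2-enoate | COc1cc(/C=C/C(=O)O[C@@H]2Cc3c(OCOC)cc(OCOC)cc3O[C@@H]2c2cc(OCOC)c(OC)c(OCOC)c2)ccc1OC(C)=O | intermediate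
25 | 4'-O-methylepigallocatechin-3-O-ferulate, (2R,3R)-2-(3,5-dihydroxy-4-methoxyphenyl)-5,7-dihydroxychroman-3-yl (E)-3-(4-hydroxy-3-methoxyphenyl)prop-2-enoate | COc1cc(/C=C/C(=O)O[C@@H]2Cc3c(O)cc(O)cc3O[C@@H]2c2cc(O)c(OC)c(O)c2)ccc1O | target

**Step count**

Total steps: 14. Longest linear sequence: 10 steps (from 7 through steps 4, 5, 6, 8, 9, 10, 11, 12, 13, 14).

**Steps most likely to fail**

1. Step 11 (proposed new method). The alkoxide may be used up by intramolecular O-alkylation (oxetane closure), or the aryl anion may be protonated before it alkylates, so that the sequence stops at the open aryl ether and ring C does not close. Fallback with known chemistry, setting out from 17 (with 3 as partner) and returning at 21: a stepwise Mitsunobu and Parham sequence. Mitsunobu inversion of 17 with 4-nitrobenzoic acid (PPh3, DIAD, THF) should give (1S,2S)-2-(benzyloxy)-3-bromo-1-[4-methoxy-3,5-bis(methoxymethoxy)phenyl]propyl 4-nitrobenzoate F1. Methanolysis (K2CO3, MeOH, 0 °C) should give the C1-epimeric alcohol F2. A second Mitsunobu reaction, now with bromophenol 3, forms the O1–C2 bond with inversion and should give the (1R)-configured bromoaryl ether F3. Bromine–lithium exchange at the aryl bromide (n-BuLi, THF, −100 °C) and warming should close ring C by Parham cyclialkylation on the primary bromide and give 21.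

2. Step 14. Acid methanolysis of the ferulate ester, and re-alkylation of the electron-rich ring A by methoxymethyl cations, may compete with the removal of five protecting groups. Fallback, setting out from 22 and returning at 25: the acid step is moved in front of the esterification and the phenols are carried as silyl ethers. Treatment of 22 with HCl in MeOH should give (2R,3R)-4'-O-methylepigallocatechin F4. Selective silylation of the four phenols (TBSCl, imidazole, DMF, 0 °C; the axial 3-OH is left free) should give the tetrakis(TBS) ether F5. Steglich esterification with 23 (DCC, DMAP) should give the silylated ester F6. Buffered fluoride (TBAF, AcOH, THF, 0 °C) should give the 4-O-acetylferulate F7. Mild cleavage of the aryl acetate (NH4OAc, aqueous MeOH, rt) should then give 25.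

3. Step 10. Chemoselectivity may be lost by activation of the secondary benzylic hydroxyl (benzylic bromide, or a cyclic phosphorane that collapses to an oxetane). Fallback, setting out from 16 and returning at 17: selective sulfonylation of the primary hydroxyl (TsCl, Et3N, Bu2SnO cat., CH2Cl2, 0 °C) should give the primary tosylate F8, and displacement with LiBr (acetone, 50 °C) should give 17.

Further compounds
F1 | step 11 | (1S,2S)-2-(benzyloxy)-3-bromo-1-[4-methoxy-3,5-bis(methoxymethoxy)phenyl]propyl 4-nitrobenzoate | O=C(O[C@H]([C@H](OCc1ccccc1)CBr)c1cc(OCOC)c(OC)c(OCOC)c1)c1ccc(cc1)[N+](=O)[O-]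
F2 | step 11 | (1S,2S)-2-(benzyloxy)-3-bromo-1-[4-methoxy-3,5-bis(methoxymethoxy)phenyl]propan-1-ol | O[C@H]([C@H](OCc1ccccc1)CBr)c1cc(OCOC)c(OC)c(OCOC)c1
F3 | step 11 | 2-bromo-1-{[(1R,2S)-2-(benzyloxy)-3-bromo-1-[4-methoxy-3,5-bis(methoxymethoxy)phenyl]propyl]oxy}-3,5-bis(methoxymethoxy)benzene | COCOc1cc(OCOC)c(Br)c(O[C@@H]([C@H](OCc2ccccc2)CBr)c2cc(OCOC)c(OC)c(OCOC)c2)c1
F4 | step 14 | (2R,3R)-2-(3,5-dihydroxy-4-methoxyphenyl)chromane-3,5,7-triol (4'-O-methylepigallocatechin) | O[C@@H]1Cc2c(O)cc(O)cc2O[C@@H]1c1cc(O)c(OC)c(O)c1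
F5 | step 14 | (2R,3R)-5,7-bis(tert-butyldimethylsilyloxy)-2-[3,5-bis(tert-butyldimethylsilyloxy)-4-methoxyphenyl]chroman-3-ol | O[C@@H]1Cc2c(O[Si](C)(C)C(C)(C)C)cc(O[Si](C)(C)C(C)(C)C)cc2O[C@@H]1c1cc(O[Si](C)(C)C(C)(C)C)c(OC)c(O[Si](C)(C)C(C)(C)C)c1
F6 | step 14 | (2R,3R)-5,7-bis(tert-butyldimethylsilyloxy)-2-[3,5-bis(tert-butyldimethylsilyloxy)-4-methoxyphenyl]chroman-3-yl (E)-3-(4-acetoxy-3-methoxyphenyl)prop-2-enoate | COc1cc(/C=C/C(=O)O[C@@H]2Cc3c(O[Si](C)(C)C(C)(C)C)cc(O[Si](C)(C)C(C)(C)C)cc3O[C@@H]2c2cc(O[Si](C)(C)C(C)(C)C)c(OC)c(O[Si](C)(C)C(C)(C)C)c2)ccc1OC(C)=O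
F7 | step 14 | (2R,3R)-2-(3,5-dihydroxy-4-methoxyphenyl)-5,7-dihydroxychroman-3-yl (E)-3-(4-acetoxy-3-methoxyphenyl)prop-2-enoate | COc1cc(/C=C/C(=O)O[C@@H]2Cc3c(O)cc(O)cc3O[C@@H]2c2cc(O)c(OC)c(O)c2)ccc1OC(C)=O
F8 | step 10 | (2R,3R)-2-(benzyloxy)-3-hydroxy-3-[4-methoxy-3,5-bis(methoxymethoxy)phenyl]propyl 4-methylbenzenesulfonate | O[C@@H]([C@H](OCc1ccccc1)COS(=O)(=O)c1ccc(C)cc1)c1cc(OCOC)c(OC)c(OCOC)c1
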